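**Retrosynthetic overview**
- The target comes from a C5/C1 trans-diol by C5 acylation and C9 desilylation; the diol comes from hydroxyl-directed reduction of a 2-butenoyl-2-hydroxycycloheptanone.
- The seven-membered ring and the C1 carbinol come from a ring-expanding α-ketol 1,2-shift (C10 moves from C5 to C1) of a cyclohexanol carrying an ene-1,2-dione, made by diazo-ketone aldol addition and diazo-to-carbonyl oxidation.
- The cis-fused keto lactone comes from a 5-silyloxy-6-methylcyclohexenone by Mukaiyama–Michael addition of a methylmalonate unit, bromination, lactonisation and decarboxylation (sets C7, C6, C11).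
- The enone comes from 2-methylcyclohex-2-enone by asymmetric conjugate borylation/oxidation (C9, C10), silylation and dehydrogenation.
- Ring order: six-membered carbocycle (purchased), then the γ-lactone, then expansion of the carbocycle to seven members.

Atom labels used below: C1 = carbinol carbon carrying the butenoyl group, C5 = CH–O(isobutyrate), C6 = CH–O(lactone), C7 = ring-fusion CH, C8 = CH2, C9 = CH–OH, C10 = CH–CH3, C11 = lactone α-carbon.
Assumption: in step 1 the Josiphos antipode is the one that gives the 3R alcohol.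

**Step 1**
Reactants: 1 2-methylcyclohex-2-en-1-one
Product: 3 (2S,3R)-3-hydroxy-2-methylcyclohexan-1-one, via pinacol boronate 2 (not isolated)
Conditions: B2pin2, CuCl (3 mol%), NaOtBu (3 mol%), (R,S)-Josiphos (3 mol%), MeOH, THF, 0 to 25 °C; then NaBO3·4H2O, THF/H2O, 25 °C
Reagents that add atoms: bis(pinacolato)diboron CC1(C)OB(OC1(C)C)B1OC(C)(C)C(C)(C)O1 (boron group of 2); sodium perborate [Na+].[Na+].O[B-]1(O)OO[B-](O)(O)OO1 (oxygen of 3)
Why: Copper-catalysed asymmetric conjugate borylation sets C9 under ligand control, α-protonation gives the trans (diequatorial, also thermodynamic) C10 methyl, and perborate oxidises C–B to C–O with retention.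

**Step 2**
Reactants: 3 (2S,3R)-3-hydroxy-2-methylcyclohexan-1-one
Product: 4 (2S,3R)-3-(tert-butyldimethylsilyloxy)-2-methylcyclohexan-1-one
Conditions: TBSCl, imidazole, DMF, 25 °C
Reagents that add atoms: tert-butyldimethylsilyl chloride CC(C)(C)[Si](C)(C)Cl
Why: Standard silyl ether protection of the secondary alcohol, which blocks the C9 oxygen through the enolate, Lewis-acid and acylation steps that follow.

**Step 3**
Reactants: 4 (2S,3R)-3-(tert-butyldimethylsilyloxy)-2-methylcyclohexan-1-one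
Product: 6 (5R,6S)-5-(tert-butyldimethylsilyloxy)-6-methylcyclohex-2-en-1-one, via trimethylsilyl enol ether 5 (not isolated)
Conditions: LiN(iPr)2, THF, −78 °C; TMSCl; then Pd(OAc)2 (10 mol%), O2 (1 atm), DMSO, 25 °C
Reagents that add atoms: chlorotrimethylsilane C[Si](C)(C)Cl (silyl group of 5)
Why: Saegusa–Ito dehydrogenation; kinetic deprotonation takes the unhindered CH2 rather than the methine, so the new double bond forms away from both stereocentres.

**Step 4**
Reactants: 6 (5R,6S)-5-(tert-butyldimethylsilyloxy)-6-methylcyclohex-2-en-1-one; 7 methylmalonic acid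
Product: 11 (3RS,3aS,5R,6S,7aR)-5-(tert-butyldimethylsilyloxy)-3,6-dimethyl-2,7-dioxooctahydro-1-benzofuran-3-carboxylic acid, via tris-silyl ketene acetal 8 (not isolated), via Michael enol silane 9 (not isolated), via trans bromo ketone 10 (not isolated)
Conditions: 7 (1.3 equiv), Et3N (3.9 equiv), TMSOTf (3.9 equiv), CH2Cl2, 0 to 25 °C; then 6, TMSOTf (10 mol%), −78 to −40 °C; NBS, −78 °C; then aq NaHCO3/THF, 25 °C; H3O+
Reagents that add atoms: trimethylsilyl triflate C[Si](C)(C)OS(=O)(=O)C(F)(F)F (silyl groups of 8, 9, 10); N-bromosuccinimide O=C1CCC(=O)N1Br (bromine of 10)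
Why: Mukaiyama–Michael addition anti to the 5-silyloxy group sets C7 and delivers a regiodefined enol silane, NBS brominates C6 trans to the new substituent, and the tethered carboxylate displaces bromide with inversion (SN2) to give the cis-fused γ-lactone.

**Step 5**
Reactants: 11 (3RS,3aS,5R,6S,7aR)-5-(tert-butyldimethylsilyloxy)-3,6-dimethyl-2,7-dioxooctahydro-1-benzofuran-3-carboxylic acid
Product: 12 (3R,3aS,5R,6S,7aR)-5-(tert-butyldimethylsilyloxy)-3,6-dimethylhexahydro-1-benzofuran-2,7-dione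
Conditions: toluene, 100 °C
Reagents that add atoms: none
Why: Thermal decarboxylation of the malonic half-acid lactone gives the lactone enol, which is protonated on the convex face (the side of H-3a and H-7a), so the C11 methyl ends on the concave face, cis to C8.

**Step 6**
Reactants: 13 (3E)-pent-3-en-2-one
Product: 15 (3E)-1-diazopent-3-en-2-one, via trifluoroacetyl diketone 14 (not isolated)
Conditions: LiN(SiMe3)2, THF, −78 °C; CF3CO2CH2CF3; aq HCl work-up; then MsN3, Et3N, H2O (1 equiv), MeCN, 25 °C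
Reagents that add atoms: 2,2,2-trifluoroethyl trifluoroacetate O=C(OCC(F)(F)F)C(F)(F)F (trifluoroacetyl group of 14); methanesulfonyl azide CS(=O)(=O)N=[N+]=[N-] (diazo nitrogens of 15)
Why: Danheiser detrifluoroacetylative diazo transfer; kinetic enolisation at the methyl group, Claisen activation and diazo transfer with loss of the trifluoroacetyl group give the α'-diazo enone without touching the alkene.

**Step 7**
Reactants: 12 (3R,3aS,5R,6S,7aR)-5-(tert-butyldimethylsilyloxy)-3,6-dimethylhexahydro-1-benzofuran-2,7-dione; 15 (3E)-1-diazopent-3-en-2-one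
Product: 17 (3R,3aS,5R,6S,7R,7aR)-5-(tert-butyldimethylsilyloxy)-7-[(3E)-1-diazo-2-oxopent-3-en-1-yl]-7-hydroxy-3,6-dimethylhexahydro-1-benzofuran-2(3H)-one, via lithiated diazo ketone 16 (not isolated)
Conditions: 15, LiN(iPr)2, THF, −78 °C; then 12, −78 °C; AcOH quench at −78 °C
Reagents that add atoms: lithium diisopropylamide [Li+].CC(C)[N-]C(C)C (lithium of 16)
Why: Aldol-type addition of a lithiated α-diazo ketone to the ketone; the axial C7–C11 bond blocks axial attack, so the nucleophile enters equatorially and the new tertiary OH is axial, on the face of the C10 methyl and the lactone oxygen.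

**Step 8**
Reactants: 17 (3R,3aS,5R,6S,7R,7aR)-5-(tert-butyldimethylsilyloxy)-7-[(3E)-1-diazo-2-oxopent-3-en-1-yl]-7-hydroxy-3,6-dimethylhexahydro-1-benzofuran-2(3H)-one
Product: 19 (3R,3aS,5R,6S,7R,8aR)-7-[(2E)-but-2-enoyl]-5-(tert-butyldimethylsilyloxy)-7-hydroxy-3,6-dimethylhexahydro-2H-cyclohepta[b]furan-2,8(3H)-dione, via hydroxy ene-1,2-dione 18 (not isolated)
Conditions: DMDO (1.05 equiv, dried acetone solution), CH2Cl2, −78 to −20 °C; concentrate cold; Al(OtBu)3 (1.5 equiv), toluene, 0 to 25 °C; aq KNaC4H4O6 work-up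
Reagents that add atoms: dimethyldioxirane CC1(C)OO1
Why: Proposed new method: a ring-expanding α-ketol (acyloin) rearrangement of a tertiary cyclohexanol bearing a 1,2-dione, run in the same flask after dimethyldioxirane converts the diazo carbon into the second carbonyl; the aluminium alkoxide of the C5 hydroxyl chelates the adjacent C1 carbonyl (syn O–C–C=O), the electron-richer C5–C10 bond (C6 is deactivated by the lactone oxygen) shifts suprafacially with retention onto the C1 carbonyl face fixed by the chelate, which forms the seven-membered ring and the C1 carbinol (OH on the face of the C10 methyl, butenoyl opposite), driven by relief of the 1,3-diaxial OH/C11 strain, loss of 1,2-dione dipole repulsion and formation of a chelated α-alkoxy-1,3-diketone; the closest known chemistry is the Lewis-acid α-ketol rearrangement (steroid D-homoannulation with aluminium alkoxides, isomerisation of β-hydroxy-α-dicarbonyls to α-hydroxy-β-dicarbonyls), not yet shown as a six-to-seven ring expansion of an ene-dione with diastereotopic migrating groups.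

**Step 9**
Reactants: 19 (3R,3aS,5R,6S,7R,8aR)-7-[(2E)-but-2-enoyl]-5-(tert-butyldimethylsilyloxy)-7-hydroxy-3,6-dimethylhexahydro-2H-cyclohepta[b]furan-2,8(3H)-dione
Product: 20 (3R,3aS,5R,6S,7S,8S,8aR)-7-[(2E)-but-2-enoyl]-5-(tert-butyldimethylsilyloxy)-7,8-dihydroxy-3,6-dimethyloctahydro-2H-cyclohepta[b]furan-2-one
Conditions: Me4NBH(OAc)3 (3 equiv), MeCN/AcOH 1:1, −30 °C
Reagents that add atoms: none
Why: Hydroxyl-directed triacetoxyborohydride reduction (Saksena–Evans type); hydride is delivered from the C1 oxygen to the same face of the more electrophilic saturated C5 ketone, giving the trans-1,2-diol while the conjugated ketone and the lactone are left alone.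

**Step 10**
Reactants: 20 (3R,3aS,5R,6S,7S,8S,8aR)-7-[(2E)-but-2-enoyl]-5-(tert-butyldimethylsilyloxy)-7,8-dihydroxy-3,6-dimethyloctahydro-2H-cyclohepta[b]furan-2-one; 21 2-methylpropanoyl chloride
Product: 23 (3R,3aS,5R,6S,7S,8S,8aR)-7-[(2E)-but-2-enoyl]-5,7-dihydroxy-3,6-dimethyl-2-oxooctahydro-2H-cyclohepta[b]furan-8-yl 2-methylpropanoate (CNP0268641.1), via silyl ether isobutyrate 22 (not isolated)
Conditions: 21, pyridine, DMAP (0.2 equiv), CH2Cl2, 0 to 25 °C; then HF·pyridine, THF, 0 to 25 °C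
Reagents that add atoms: 2-methylpropanoyl chloride (21) CC(C)C(Cl)=O
Why: DMAP-catalysed esterification acylates the only free secondary hydroxyl (the tertiary α-keto hydroxyl is inert), and acidic fluoride desilylation then frees the C9 hydroxyl without base, so no acyl migration or oxa-Michael closure occurs.

**Compound list**
1 | 2-methylcyclohex-2-en-1-one | CC1=CCCCC1=O | starting material
2 | (2S,3R)-2-methyl-3-(4,4,5,5-tetramethyl-1,3,2-dioxaborolan-2-yl)cyclohexan-1-one | O=C1[C@@H](C)[C@H](B2OC(C)(C)C(C)(C)O2)CCC1 | intermediate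
3 | (2S,3R)-3-hydroxy-2-methylcyclohexan-1-one (trans) | O=C1[C@@H](C)[C@H](O)CCC1 | intermediate
4 | (2S,3R)-3-(tert-butyldimethylsilyloxy)-2-methylcyclohexan-1-one | O=C1[C@@H](C)[C@H](O[Si](C)(C)C(C)(C)C)CCC1 | intermediate
5 | (5R,6S)-5-(tert-butyldimethylsilyloxy)-6-methyl-1-(trimethylsilyloxy)cyclohex-1-ene | C[Si](C)(C)OC1=CCC[C@@H](O[Si](C)(C)C(C)(C)C)[C@@H]1C | intermediate
6 | (5R,6S)-5-(tert-butyldimethylsilyloxy)-6-methylcyclohex-2-en-1-one (trans) | O=C1[C@@H](C)[C@H](O[Si](C)(C)C(C)(C)C)CC=C1 | intermediate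
7 | methylmalonic acid | CC(C(=O)O)C(=O)O | starting material
8 | trimethylsilyl 2-methyl-3,3-bis(trimethylsilyloxy)prop-2-enoate | CC(C(=O)O[Si](C)(C)C)=C(O[Si](C)(C)C)O[Si](C)(C)C | intermediate
9 | bis(trimethylsilyl) 2-[(1R,4S,5R)-5-(tert-butyldimethylsilyloxy)-4-methyl-3-(trimethylsilyloxy)cyclohex-2-en-1-yl]-2-methylpropanedioate | C[Si](C)(C)OC1=C[C@H](C(C)(C(=O)O[Si](C)(C)C)C(=O)O[Si](C)(C)C)C[C@@H](O[Si](C)(C)C(C)(C)C)[C@@H]1C | intermediate
10 | bis(trimethylsilyl) 2-[(1S,2S,4S,5R)-2-bromo-5-(tert-butyldimethylsilyloxy)-4-methyl-3-oxocyclohexyl]-2-methylpropanedioate (Br trans to the malonyl group) | O=C1[C@@H](C)[C@H](O[Si](C)(C)C(C)(C)C)C[C@@H](C(C)(C(=O)O[Si](C)(C)C)C(=O)O[Si](C)(C)C)[C@@H]1Br | intermediate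
11 | (3RS,3aS,5R,6S,7aR)-5-(tert-butyldimethylsilyloxy)-3,6-dimethyl-2,7-dioxooctahydro-1-benzofuran-3-carboxylic acid (cis-fused; both C3 epimers) | O=C1[C@@H](C)[C@H](O[Si](C)(C)C(C)(C)C)C[C@@H]2[C@H]1OC(=O)C2(C)C(=O)O | intermediate
12 | (3R,3aS,5R,6S,7aR)-5-(tert-butyldimethylsilyloxy)-3,6-dimethylhexahydro-1-benzofuran-2,7-dione | O=C1[C@@H](C)[C@H](O[Si](C)(C)C(C)(C)C)C[C@@H]2[C@H]1OC(=O)[C@@H]2C | intermediate
13 | (3E)-pent-3-en-2-one | C/C=C/C(C)=O | starting material
14 | (5E)-1,1,1-trifluorohept-5-ene-2,4-dione | C/C=C/C(=O)CC(=O)C(F)(F)F | intermediate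
15 | (3E)-1-diazopent-3-en-2-one | C/C=C/C(=O)C=[N+]=[N-] | intermediate
16 | (3E)-1-diazo-1-lithiopent-3-en-2-one | C/C=C/C(=O)C([Li])=[N+]=[N-] | intermediate
17 | (3R,3aS,5R,6S,7R,7aR)-5-(tert-butyldimethylsilyloxy)-7-[(3E)-1-diazo-2-oxopent-3-en-1-yl]-7-hydroxy-3,6-dimethylhexahydro-1-benzofuran-2(3H)-one | C/C=C/C(=O)C(=[N+]=[N-])[C@]1(O)[C@@H](C)[C@H](O[Si](C)(C)C(C)(C)C)C[C@@H]2[C@H]1OC(=O)[C@@H]2C | intermediate
18 | (3E)-1-[(3R,3aS,5R,6S,7S,7aR)-5-(tert-butyldimethylsilyloxy)-7-hydroxy-3,6-dimethyl-2-oxooctahydro-1-benzofuran-7-yl]pent-3-ene-1,2-dione | C/C=C/C(=O)C(=O)[C@]1(O)[C@@H](C)[C@H](O[Si](C)(C)C(C)(C)C)C[C@@H]2[C@H]1OC(=O)[C@@H]2C | intermediate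
19 | (3R,3aS,5R,6S,7R,8aR)-7-[(2E)-but-2-enoyl]-5-(tert-butyldimethylsilyloxy)-7-hydroxy-3,6-dimethylhexahydro-2H-cyclohepta[b]furan-2,8(3H)-dione | C/C=C/C(=O)[C@]1(O)[C@@H](C)[C@H](O[Si](C)(C)C(C)(C)C)C[C@@H]2[C@@H](OC(=O)[C@@H]2C)C1=O | intermediate
20 | (3R,3aS,5R,6S,7S,8S,8aR)-7-[(2E)-but-2-enoyl]-5-(tert-butyldimethylsilyloxy)-7,8-dihydroxy-3,6-dimethyloctahydro-2H-cyclohepta[b]furan-2-one | C/C=C/C(=O)[C@]1(O)[C@@H](C)[C@H](O[Si](C)(C)C(C)(C)C)C[C@@H]2[C@@H](OC(=O)[C@@H]2C)[C@@H]1O | intermediate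
21 | 2-methylpropanoyl chloride | CC(C)C(Cl)=O | starting material
22 | (3R,3aS,5R,6S,7S,8S,8aR)-7-[(2E)-but-2-enoyl]-5-(tert-butyldimethylsilyloxy)-7-hydroxy-3,6-dimethyl-2-oxooctahydro-2H-cyclohepta[b]furan-8-yl 2-methylpropanoate | C/C=C/C(=O)[C@]1(O)[C@@H](C)[C@H](O[Si](C)(C)C(C)(C)C)C[C@@H]2[C@@H](OC(=O)[C@@H]2C)[C@@H]1OC(=O)C(C)C | intermediate
23 | (3R,3aS,5R,6S,7S,8S,8aR)-7-[(2E)-but-2-enoyl]-5,7-dihydroxy-3,6-dimethyl-2-oxooctahydro-2H-cyclohepta[b]furan-8-yl 2-methylpropanoate | C/C=C/C(=O)[C@]1(O)[C@@H](C)[C@H](O)C[C@@H]2[C@@H](OC(=O)[C@@H]2C)[C@@H]1OC(=O)C(C)C | target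

**Step count**
Total: 10 steps. Longest linear sequence: 9 steps (steps 1–5 and 7–10); step 6 is a one-step side branch.

**Three steps most likely to fail**

Step 4. The malonate-derived ketene acetal is a weak nucleophile, enone 6 can aromatise by loss of silanol, and three events share one flask.

Step 8 (the proposed new step). The shift may be thermodynamically marginal for a six-to-seven expansion, C6 may migrate in place of C10, or the hydroxy enone may close by oxa-Michael addition. The fallback uses known chemistry, sets out from 17 and comes back at 19. Rh2(OAc)4 (1 mol%, CH2Cl2, 25 °C) turns the diazo group into a carbenoid that triggers the known 1,2-alkyl shift of β-hydroxy-α-diazo carbonyl compounds, giving the ring-expanded β-diketone (3R,3aS,5R,6R,8aR)-7-[(2E)-but-2-enoyl]-5-(tert-butyldimethylsilyloxy)-3,6-dimethylhexahydro-2H-cyclohepta[b]furan-2,8(3H)-dione F1. Its potassium enolate (KN(SiMe3)2, THF, −78 °C) is hydroxylated with the enantiomer of (camphorsulfonyl)oxaziridine that delivers oxygen to the face of the C10 methyl, giving 19. Substrate bias in this hydroxylation favours the opposite face, so the C1 epimers may need separation.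

Step 9. The directed hydride could also reach the butenoyl ketone, which is α to the same hydroxyl.

**Further compounds**
F1 | step 8 | (3R,3aS,5R,6R,8aR)-7-[(2E)-but-2-enoyl]-5-(tert-butyldimethylsilyloxy)-3,6-dimethylhexahydro-2H-cyclohepta[b]furan-2,8(3H)-dione (C7 epimers and enol) | C/C=C/C(=O)C1[C@@H](C)[C@H](O[Si](C)(C)C(C)(C)C)C[C@@H]2[C@@H](OC(=O)[C@@H]2C)C1=O
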